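Decide first which charge to raise in the next flask, reagent or catalyst, to get a higher rate of making left-handed product at the conversion mark of 20%.

all flasks: catalyst 0.34 mol%; added ligand 3.5 mM
- birch: left-handed substrate 0.54 M; right-handed substrate 0.54 M; reagent 0.80 equiv; run made earlier
- cedar: left-handed substrate 1.2 M; right-handed substrate 1.2 M; reagent 0.80 equiv; run made earlier
- elm: left-handed substrate 0.80 M; right-handed substrate 0.80 M; reagent 1.2 equiv; run made earlier
- flask: left-handed substrate 0.80 M; right-handed substrate 0.80 M; reagent 0.800 equiv

| run | time / h | left-handed product / % | left-handed substrate / % |
|---|---|---|---|
| birch | 12.0 | 4.0 | 46.5 |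
| birch | 25.0 | 6.1 | 46.3 |
| birch | 40.0 | 6.6 | 42.9 |
| birch | 50.0 | 8.0 | 45.6 |
| cedar | 12.0 | 16.5 | 35.9 |
| cedar | 25.0 | 20.7 | 32.2 |
| cedar | 40.0 | 23.3 | 33.2 |
| cedar | 50.0 | 23.8 | 30.7 |
| elm | 6.00 | 10.3 | 40.3 |
| elm | 15.0 | 15.0 | 37.7 |
| elm | 30.0 | 18.0 | 35.6 |
| elm | 50.0 | 22.8 | 31.1 |

(scatter of a reading: 1 percentage point)

- catalyst is single-handed; left-handed substrate and right-handed substrate are mirror images of each other, charged as a racemate, each of them at the stated concentration
- what may be going on: reagent + catalyst + right-handed substrate -> catalyst + right-handed product; reagent + catalyst + left-handed substrate -> catalyst + left-handed product; catalyst + added ligand <-> idle complex; left-handed substrate <-> right-handed substrate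

- apparent order in reagent when 20% of the left-handed substrate and right-handed substrate together are converted (percent change of the rate of making left-handed product for one percent more reagent charged)
- apparent order in catalyst when 20% of the left-handed substrate and right-handed substrate together are converted (percent change of the rate of making left-handed product for one percent more catalyst charged)

The zero of your scale is a reagent in large excess: its level stays near its charge, so one percent more charged gives one percent more rate, an order of one. This flask sits elsewhere on that scale. It holds 0.640 M of reagent against 1.60 M of both substrates together, so reagent is the limiting reagent. Each substrate converted uses one reagent, so the mark takes 0.320 M and leaves [reagent] at 0.320 M. Extra reagent charged does not change the amount used by the mark, so all of it lands on what is left. Charge over what is left gives 2.00; call this ratio the reagent leverage. It is the order in reagent at fixed conversion if the rate follows [reagent] and the working catalyst is unchanged, and it stands above the zero.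

The forecast gives 1.4 for reagent, from “first order, but at fixed conversion the remaining reagent gives” a smaller ratio, and 1.6 for catalyst. You have no catalyst figure of your own. The forecast's numbers put catalyst ahead, while your leverage for reagent stands above the forecast's order in catalyst, so the decision hangs on this difference.

The simulation gives 2.3 for reagent and 2.6 for catalyst, so for one percent more charged, catalyst gives the larger change in rate.

    reagent + catalyst + right-handed substrate → catalyst + right-handed product (k = 0.00440 /M²/s)
    reagent + catalyst + left-handed substrate → catalyst + left-handed product (k = 0.00810 /M²/s)
    catalyst + added ligand ⇌ idle complex (K = 5100 /M, k = 0.0240 /M/s)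
    left-handed substrate ⇌ right-handed substrate (k = 5.90 × 10⁻⁵ /s)

After 40.0 h, idle complex holds 85.6% of the catalyst charged. The reagent leverage of 2.00 stands 0.300 below the order found. With twice the reagent, what is left at the mark grows by a factor of 3.00, and the rate grows by a factor of 6.82.

(The earlier runs and the new flask come from a simulation from invented constants, noise included.)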